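**Retrosynthetic overview**
1. The target is 5,7-dihydroxy-6,8-dimethyl-2-tridecyl-4H-chromen-4-one. The strategy rests on its fully substituted benzene ring (C4a, C5, C6, C7, C8, C8a), whose substituents alternate: O1 on C8a, Me on C8, OH on C7, Me on C6, OH on C5 and the C4 carbonyl on C4a.
2. The pyranone ring is made last. Cleaving the two O-ethyl groups, the O1–C2 bond (6-endo oxa-Michael of an o-hydroxyaryl ynone) and the C4–C4a bond (Friedel–Crafts acylation with hexadec-2-ynoyl chloride, from pentadec-1-yne and CO2) leads back to 3,5-diethoxy-2,4-dimethylphenol.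
3. The benzene ring comes from benzannulation of 3-ethoxy-2-methylcyclobut-2-en-1-one (as its vinylketene it supplies C8a, C6, C5, C4a) with 1-ethoxyprop-1-yne (C8, C7). The bonds formed are C8a–C8, C6–C7 and C8a–C4a.
4. The cyclobutenone comes from a [2+2] cycloaddition of ketene with the same ynol ether.
5. Ring order: cyclobutenone (step 1), benzene ring (step 2), pyranone ring (step 6).

Key step: step 2

Remark: the target has no stereocentre and no stereogenic double bond, so the "single enantiomer" is the achiral compound as drawn and no stereocontrol is needed.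

**Route**

Step 1
Reactants: 1 acetyl chloride; 2 1-ethoxyprop-1-yne
Product: 4 3-ethoxy-2-methylcyclobut-2-en-1-one, via ketene 3 (not isolated)
Conditions: Et3N (2.2 equiv), 1 (2 equiv, slow addition), MeCN, 0 °C → rt
Reagents that add atoms: none
Why: Dehydrochlorination of acetyl chloride gives ketene, which should undergo the standard ketene–alkoxyalkyne [2+2] cycloaddition, the nucleophilic methyl-bearing alkyne carbon bonding to the ketene carbonyl carbon so that the methyl ends up at C2 and the ethoxy group at C3.

Step 2
Reactants: 4 3-ethoxy-2-methylcyclobut-2-en-1-one; 2 1-ethoxyprop-1-yne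
Product: 9 3,5-diethoxy-2,4-dimethylphenol, via vinylketene 5 (not isolated), via vinylcyclobutenone 6 (not isolated), via dienylketene 7 (not isolated), via cyclohexadienone 8 (not isolated)
Conditions: 2 (2.5 equiv), PhMe, sealed tube, 80 °C, then 110 °C
Reagents that add atoms: none
Why: Thermal conrotatory 4π opening of 4 (cleavage of the C1–C4 bond) should give the 2-ethoxyvinyl(methyl)ketene 5, which adds the ynol ether in a [2+2] cycloaddition to give 6; a second 4π opening gives the dienylketene 7, 6π electrocyclization gives the dienone 8, and tautomerization gives the phenol 9. The closest known reaction type is the Danheiser benzannulation of a cyclobutenone with an alkoxyalkyne. The benzene ring, the only ring that persists, is closed by the thermal disrotatory 6π electrocyclization of 7, in which the ketene carbon bonds to the terminal CH2 (future C8a–C4a bond) after the [2+2] step has formed the future C8a–C8 and C6–C7 bonds. No stereocentre is created that survives, since the quaternary carbon of 6 is racemic and is lost on ring opening. The step needs the [2+2] regiochemistry, which the polarization of the ynol ether secures: its methyl-bearing carbon is the nucleophilic one and bonds to the electrophilic ketene carbonyl carbon, placing the methyl ortho and the ethoxy group meta to the new hydroxyl. The step also needs the alkyne to survive until it is consumed, which is why the cycloaddition is run at 80 °C, below the temperature of retro-ene loss of ethylene, before the final electrocyclic stage is driven at 110 °C.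

Step 3
Reactants: 10 pentadec-1-yne
Product: 13 hexadec-2-ynoic acid, via lithium acetylide 11 (not isolated), via lithium carboxylate 12 (not isolated)
Conditions: n-BuLi, THF, −78 °C; CO2, −78 °C → rt; aq. HCl
Reagents that add atoms: carbon dioxide, O=C=O
Why: Deprotonation of the terminal alkyne and carboxylation of the lithium acetylide with CO2 is the standard route to alk-2-ynoic acids.

Step 4
Reactants: 13 hexadec-2-ynoic acid
Product: 14 hexadec-2-ynoyl chloride
Conditions: (COCl)2, cat. DMF, CH2Cl2, 0 °C → rt
Reagents that add atoms: oxalyl chloride, ClC(=O)C(=O)Cl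
Why: Vilsmeier-type activation with oxalyl chloride and catalytic DMF should convert the acid into the acid chloride at low temperature without addition to the conjugated triple bond.

Step 5
Reactants: 9 3,5-diethoxy-2,4-dimethylphenol; 14 hexadec-2-ynoyl chloride
Product: 15 1-(2,4-diethoxy-6-hydroxy-3,5-dimethylphenyl)hexadec-2-yn-1-one
Conditions: AlCl3 (2.2 equiv), CH2Cl2, −20 → 0 °C; ice/1 M HCl
Reagents that add atoms: none
Why: In this Friedel–Crafts acylation the alkynoyl chloride–AlCl3 complex should attack the only unsubstituted ring carbon of 9, which is ortho to the aluminium phenoxide and ortho/para to the two ethoxy groups, while the excess Lewis acid ties up the phenol oxygen so that C-acylation is favoured over ester formation.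

Step 6
Reactants: 15 1-(2,4-diethoxy-6-hydroxy-3,5-dimethylphenyl)hexadec-2-yn-1-one
Product: 17 5,7-diethoxy-6,8-dimethyl-2-tridecyl-4H-chromen-4-one, via enaminone 16 (not isolated)
Conditions: Et2NH (2 equiv), EtOH, rt → reflux
Reagents that add atoms: none
Why: Aza-Michael addition of diethylamine to the ynone should give the β-enaminone, in which the ortho hydroxyl can only attack the β-carbon in a 6-endo addition–elimination (oxa-Michael with loss of Et2NH), so the chromone is expected and not the 5-exo aurone.

Step 7
Reactants: 17 5,7-diethoxy-6,8-dimethyl-2-tridecyl-4H-chromen-4-one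
Product: 18 5,7-dihydroxy-6,8-dimethyl-2-tridecyl-4H-chromen-4-one
Conditions: BBr3 (5 equiv), CH2Cl2, −78 °C → rt; then H2O
Reagents that add atoms: none
Why: BBr3 ether cleavage (Lewis acid complexation, then bromide attack on the ethyl group) should remove both ethyl groups, the C5 ether assisted by chelation to the C4 carbonyl and the C7 ether being twisted out of conjugation by its two ortho methyls, while the chromone core is stable to the reagent.

**Compound list**
1 | acetyl chloride | CC(=O)Cl | starting material
2 | 1-ethoxyprop-1-yne | CCOC#CC | starting material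
3 | ketene (ethenone) | C=C=O | intermediate
4 | 3-ethoxy-2-methylcyclobut-2-en-1-one | CCOC1=C(C)C(=O)C1 | intermediate
5 | 3-ethoxy-2-methylbuta-1,3-dien-1-one (vinylketene) | C=C(OCC)C(C)=C=O | intermediate
6 | 3-ethoxy-4-(1-ethoxyethenyl)-2,4-dimethylcyclobut-2-en-1-one (racemic) | CCOC(=C)C1(C)C(=O)C(C)=C1OCC | intermediate
7 | (3E)-3,5-diethoxy-2,4-dimethylhexa-1,3,5-trien-1-one (dienylketene, ketene and vinyl termini cis) | O=C=C(C)/C(OCC)=C(C)\C(OCC)=C | intermediate
8 | 3,5-diethoxy-2,4-dimethylcyclohexa-2,4-dien-1-one | O=C1CC(OCC)=C(C)C(OCC)=C1C | intermediate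
9 | 3,5-diethoxy-2,4-dimethylphenol | CCOc1cc(O)c(C)c(OCC)c1C | intermediate
10 | pentadec-1-yne | CCCCCCCCCCCCCC#C | starting material
11 | lithium pentadec-1-yn-1-ide | [Li]C#CCCCCCCCCCCCCC | intermediate
12 | lithium hexadec-2-ynoate | CCCCCCCCCCCCCC#CC(=O)[O-].[Li+] | intermediate
13 | hexadec-2-ynoic acid | CCCCCCCCCCCCCC#CC(=O)O | intermediate
14 | hexadec-2-ynoyl chloride | CCCCCCCCCCCCCC#CC(=O)Cl | intermediate
15 | 1-(2,4-diethoxy-6-hydroxy-3,5-dimethylphenyl)hexadec-2-yn-1-one | CCCCCCCCCCCCCC#CC(=O)c1c(O)c(C)c(OCC)c(C)c1OCC | intermediate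
16 | (2E)-3-(diethylamino)-1-(2,4-diethoxy-6-hydroxy-3,5-dimethylphenyl)hexadec-2-en-1-one | CCCCCCCCCCCCC/C(N(CC)CC)=C\C(=O)c1c(O)c(C)c(OCC)c(C)c1OCC | intermediate
17 | 5,7-diethoxy-6,8-dimethyl-2-tridecyl-4H-chromen-4-one | CCCCCCCCCCCCCc1cc(=O)c2c(OCC)c(C)c(OCC)c(C)c2o1 | intermediate
18 | 5,7-dihydroxy-6,8-dimethyl-2-tridecyl-4H-chromen-4-one | CCCCCCCCCCCCCc1cc(=O)c2c(O)c(C)c(O)c(C)c2o1 | target

**Step count**
Total: 7 steps. Longest linear sequence: 5 steps (1 → 2 → 5 → 6 → 7, or equally 3 → 4 → 5 → 6 → 7).

**Steps most likely to fail**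

Step 2 (key step). The donor-stabilized cyclobutenone may open too slowly at 80 °C, so that at the temperature it needs the ethoxyalkyne fragments by retro-ene loss of ethylene. The vinylketene may also be used up by dimerization or by acylating the product phenol before it meets the alkyne. The fallback gives up the annulation and uses the mirror symmetry of the arene, in which either oxygen ortho to the acyl group can become O1. It sets out from acid chloride 14 and comes back to the route at target 18. Commercial 2,4,6-trimethoxytoluene is lithiated between two methoxy groups (n-BuLi, TMEDA, THF, 0 °C) to (2,4,6-trimethoxy-3-methylphenyl)lithium F1, which is methylated with iodomethane to 1,3,5-trimethoxy-2,4-dimethylbenzene F2. Friedel–Crafts acylation of its single free position with 14 (AlCl3, CH2Cl2, −20 °C) should give 1-(2,4,6-trimethoxy-3,5-dimethylphenyl)hexadec-2-yn-1-one F3. BCl3 (CH2Cl2, −78 → 0 °C) should remove one methyl ether ortho to the carbonyl by chelation control, giving 1-(2-hydroxy-4,6-dimethoxy-3,5-dimethylphenyl)hexadec-2-yn-1-one F4. Diethylamine in ethanol should then close the pyranone by way of (2E)-3-(diethylamino)-1-(2-hydroxy-4,6-dimethoxy-3,5-dimethylphenyl)hexadec-2-en-1-one F5 to 5,7-dimethoxy-6,8-dimethyl-2-tridecyl-4H-chromen-4-one F6, and BBr3 (CH2Cl2, −78 °C → rt) should demethylate this to 18.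

Step 5. Acylation may take place at the phenol oxygen instead of at carbon, and the aryl ynoate could then cyclize by acid-promoted hydroarylation to a coumarin; chloride may also add across the Lewis-acid-activated triple bond. The fallback builds the ynone by carbonyl addition and oxidation in place of electrophilic acylation. It sets out from phenol 9 and lithium acetylide 11 (made from alkyne 10) and comes back at ynone 15. Magnesium-mediated ortho-formylation of 9 (MgCl2, Et3N, paraformaldehyde, MeCN, reflux) should give 2,4-diethoxy-6-hydroxy-3,5-dimethylbenzaldehyde F7. Addition of 11 (2.2 equiv, THF, −78 → 0 °C; aq. NH4Cl) should give racemic 1-(2,4-diethoxy-6-hydroxy-3,5-dimethylphenyl)hexadec-2-yn-1-ol F8, and MnO2 (CH2Cl2, rt) should oxidize the benzylic propargylic alcohol to 15.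

Step 1. Ketene generated in the flask may dimerize, or be intercepted by acetyl chloride and the amine, faster than it adds to the internal ynol ether. The fallback uses the more electrophilic dichloroketene and removes the chlorines afterwards. It sets out from alkyne 2 and comes back at cyclobutenone 4. Dichloroketene F9, generated from trichloroacetyl chloride with zinc–copper couple in Et2O, should add to 2 with the same regiochemistry to give 4,4-dichloro-3-ethoxy-2-methylcyclobut-2-en-1-one F10. Reductive dechlorination with zinc dust (AcOH, TMEDA, EtOH, 0 °C → rt) should then give 4.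

**Further compounds**
F1 | step 2 | (2,4,6-trimethoxy-3-methylphenyl)lithium | [Li]c1c(OC)cc(OC)c(C)c1OC
F2 | step 2 | 1,3,5-trimethoxy-2,4-dimethylbenzene | COc1cc(OC)c(C)c(OC)c1C
F3 | step 2 | 1-(2,4,6-trimethoxy-3,5-dimethylphenyl)hexadec-2-yn-1-one | CCCCCCCCCCCCCC#CC(=O)c1c(OC)c(C)c(OC)c(C)c1OC
F4 | step 2 | 1-(2-hydroxy-4,6-dimethoxy-3,5-dimethylphenyl)hexadec-2-yn-1-one | CCCCCCCCCCCCCC#CC(=O)c1c(O)c(C)c(OC)c(C)c1OC
F5 | step 2 | (2E)-3-(diethylamino)-1-(2-hydroxy-4,6-dimethoxy-3,5-dimethylphenyl)hexadec-2-en-1-one | CCCCCCCCCCCCC/C(N(CC)CC)=C\C(=O)c1c(O)c(C)c(OC)c(C)c1OC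
F6 | step 2 | 5,7-dimethoxy-6,8-dimethyl-2-tridecyl-4H-chromen-4-one | CCCCCCCCCCCCCc1cc(=O)c2c(OC)c(C)c(OC)c(C)c2o1
F7 | step 5 | 2,4-diethoxy-6-hydroxy-3,5-dimethylbenzaldehyde | CCOc1c(C)c(O)c(C=O)c(OCC)c1C
F8 | step 5 | 1-(2,4-diethoxy-6-hydroxy-3,5-dimethylphenyl)hexadec-2-yn-1-ol (racemic) | CCCCCCCCCCCCCC#CC(O)c1c(O)c(C)c(OCC)c(C)c1OCC
F9 | step 1 | dichloroketene | ClC(Cl)=C=O
F10 | step 1 | 4,4-dichloro-3-ethoxy-2-methylcyclobut-2-en-1-one | CCOC1=C(C)C(=O)C1(Cl)Cl
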